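1. The leftover of substrate reads 0 % at 6.00 h in Thursday's run, yet target still reads 24.8 % there and 25.3 % at 8.00 h. So I take it that charge is still sitting in intermediate A and feeding target.

| flask | substrate | partner | remark | time |
|---|---|---|---|---|
| Thursday's | 0.80 M | 3 equiv | run made earlier |  |
| flask | 0.80 M | 1.50 equiv |  | 6.0 d |

Thursday's run (percent of the substrate charged)

| time / h | target / % | substrate / % |
|---|---|---|
| 3.00 | 18.8 | 4.2 |
| 6.00 | 24.8 | 0 |
| 8.00 | 25.3 | 0 |
| 12.0 | 20.7 | 0 |
| 15.0 | 15.9 | 0 |

(scatter of a reading: 1 percentage point)

1. the best time, 6.0 d at the latest, for target
2. the amount of target, in percent of the substrate charged, at that time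
3. the first time at which target reaches 8.5 %, in the same percent, in d

- in percentages every species weighs as the substrate in it: one side product counts as two
- what may be going on: substrate -> intermediate A; substrate <-> intermediate B; partner + intermediate A -> target; substrate + intermediate B -> side product; target -> over-reaction product

2. The substrate reading of Thursday's run at 3.00 h, taken as a first-order decay, gives a substrate lifetime of about 0.946 h, which I treat as a lag before the chain from intermediate A through target starts.

3. First way: suppose that in Thursday's run making and using of target share one rate constant. Target then follows time times a falling exponential, counted after the lag, and peaks at the inverse of that constant. The peak read near 8.00 h gives 0.142 h⁻¹.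

4. Second way: the same curve through the last two readings gives 0.168 h⁻¹. The two are close, so I use their mean, 0.155 h⁻¹. The plain tail slope gives 0.0879 h⁻¹, less than the first way. I count that slope as the cheat, since on this curve a tail is still being fed.

5. Making takes partner and intermediate A together, so I treat it as pseudo-first-order and scale its constant by the charge ratio of the flask to Thursday's run, 0.500, neglecting partner spent. Scaling the early reading of Thursday's run, I expect the flask to hold about 9.40 % at 3.00 h, and so to reach 8.5 % at about 0.113 d.

6. The peak of target is the crossing where making equals using. With the using constant held, its height relative to the equal-constant chain is the height factor, the charge ratio raised to one over (one minus the charge ratio), times Euler's number: 0.680. Applied to the peak read in Thursday's run, this gives my estimate for the flask, 17.2 % at 0.412 d.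

7. The forecast, reached by “Stepping this through by hand”, gives 0.37 d, 19.5 % and 0.1 d, higher than my peak and earlier. The flask gives 0.353 d, 17.0 % and 0.108 d.

    substrate → intermediate A (k = 0.860 h⁻¹)
    substrate ⇌ intermediate B (K = 2.10, k = 0.120 h⁻¹)
    partner + intermediate A → target (k = 0.0670 M⁻¹ h⁻¹)
    substrate + intermediate B → side product (k = 0.830 M⁻¹ h⁻¹)
    target → over-reaction product (k = 0.190 h⁻¹)

At 0.353 d the flask holds target 17.0 % against intermediate A 52.4 %, a ratio of 0.324, and the making constant at the partner then present over the using constant is 0.324, the same crossing. The height factor of 0.680 stands against 0.637, the flask's peak over Thursday's peak without scatter, and for the neighbouring flask with 2.50 equiv of partner it gives 0.910 against a simulated 0.897.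

The readings come from a simulation for substances that don't exist, and the scatter is random.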